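The only stereocentre comes from (S)-citronellol and stays S in every intermediate. All three furans are made in step 14.

Each furan is read as a buta-1,3-diene, C2=C3–C4=C5, whose termini C2 and C5 have been bridged by O1. The alkyl branch already sits on C4 (rings A and B) or C3 (ring C). The plan rests on cutting all six C–O bonds of rings A, B and C at once, back to an acyclic (S)-heptaene methyl ester holding three 2-substituted 1,3-dienes. One photooxygenation installs three O2 bridges. Then, in the dark, base and acid convert the three dihydrodioxines into the furans. The heptaene comes from three Suzuki couplings, ordered so that a boronate and a bromoalkene never share one molecule. (S)-Citronellol supplies the stereocentre.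

Key step: step 14

Assumption: rings are lettered A (beside the acrylate), B (central) and C (terminal), and furan atoms are numbered O1, C2–C5; the enantiomeric purity of 32 is that of commercial (S)-citronellol, because no step touches the stereocentre.

**Fragment 1: dienoate boronate**

Step 1
Reactants: 1 3,3-diethoxyprop-1-yne; 2 pinacolborane
Product: 4 (E)-3-(4,4,5,5-tetramethyl-1,3,2-dioxaborolan-2-yl)prop-2-enal, via acetal boronate 3 (not isolated)
Conditions: Cp2ZrHCl (5 mol %), Et3N (10 mol %), neat, 60 °C; then TsOH·H2O (cat.), THF–H2O, rt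
Reagents that add atoms: water, O
Why: Zirconocene-hydride-catalysed hydroboration adds H–B syn and anti-Markovnikov to the terminal alkyne, so only the E-alkenylboronate should form, and the acetal hydrolysis that follows is mild enough to leave the pinacol ester in place.

Step 2
Reactants: 4 (E)-3-(pinacolboryl)prop-2-enal; 5 methyl 2-(triphenylphosphoranylidene)propanoate
Product: 6 methyl (2E,4E)-2-methyl-5-(4,4,5,5-tetramethyl-1,3,2-dioxaborolan-2-yl)penta-2,4-dienoate
Conditions: CH2Cl2, rt
Reagents that add atoms: none
Why: Wittig olefination with an α-methyl, ester-stabilised ylide should give the 2E-enoate by its usual preference for the trans-oxaphosphetane, while the 4E-alkenylboronate is a spectator.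

**Fragment 2: bromotriene**

Step 3
Reactants: 7 hepta-1,6-diyne
Product: 9 2,6-dibromohepta-1,6-diene, via bis-bromoboration adduct 8 (not isolated)
Conditions: 9-bromo-9-BBN (2.4 equiv), CH2Cl2, 0 °C; AcOH, 0 °C → rt
Reagents that add atoms: 9-bromo-9-borabicyclo[3.3.1]nonane, BrB1C2CCCC1CCC2
Why: Bromoboration delivers B and Br syn across each terminal alkyne with bromine on the internal carbon, and protodeboronation with acetic acid then leaves a 2-bromo-1-alkene at both ends.

Step 4
Reactants: 9 2,6-dibromohepta-1,6-diene; 10 vinylboronic acid pinacol ester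
Product: 11 7-bromo-3-methylideneocta-1,7-diene
Conditions: 9 (3 equiv), 10 (1 equiv), Pd(PPh3)4 (3 mol %), K3PO4 (2 M aq), THF, 50 °C, BHT (trace); surplus 9 recovered by fractional distillation
Reagents that add atoms: none
Why: Suzuki–Miyaura coupling in which a threefold excess of the cheap symmetric dibromide holds double vinylation down on statistical grounds and creates the ring C diene.

**Main chain**

Step 5
Reactants: 12 (S)-citronellol
Product: 13 (S)-tert-butyl[(3,7-dimethyloct-6-en-1-yl)oxy]dimethylsilane
Conditions: TBSCl, imidazole, CH2Cl2, 0 °C → rt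
Reagents that add atoms: tert-butyldimethylsilyl chloride, CC(C)(C)[Si](C)(C)Cl
Why: Standard silylation masks the C1 hydroxyl so that the alcohol made next at the other chain end is the only free one.

Step 6
Reactants: 13 (S)-citronellyl TBS ether
Product: 15 (S)-6-[(tert-butyldimethylsilyl)oxy]-4-methylhexan-1-ol, via aldehyde 14 (not isolated)
Conditions: O3, CH2Cl2–MeOH, −78 °C; NaBH4, −78 °C → rt
Reagents that add atoms: ozone, [O-][O+]=O
Why: Ozonolysis with borohydride work-up cleaves the only C=C bond, removes the isopropylidene carbons and ends at the primary alcohol, with the stereocentre three bonds away from any reacting atom.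

Step 7
Reactants: 15 (S)-6-(TBS-oxy)-4-methylhexan-1-ol
Product: 16 (S)-tert-butyl[(6-iodo-3-methylhexyl)oxy]dimethylsilane
Conditions: I2, PPh3, imidazole, CH2Cl2, 0 °C → rt
Reagents that add atoms: iodine, II
Why: Appel-type iodination converts the unhindered primary alcohol by SN2 displacement of the oxyphosphonium ion under imidazole buffering that the silyl ether tolerates.

Step 8
Reactants: 16 (S)-iodide; 17 lithium acetylide–ethylenediamine complex
Product: 18 (S)-tert-butyldimethyl[(3-methyloct-7-yn-1-yl)oxy]silane
Conditions: DMSO–THF, 0 °C → rt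
Reagents that add atoms: none
Why: SN2 alkylation of lithium acetylide by a primary iodide in a dipolar aprotic medium adds the two carbons that become C4 and C5 of ring A.

Step 9
Reactants: 18 (S)-silyloxy alkyne
Product: 21 (S)-7-bromo-3-methyloct-7-en-1-ol, via bromoboration adduct 19 (not isolated), via silyl ether bromoalkene 20 (not isolated)
Conditions: 9-bromo-9-BBN (2 equiv), CH2Cl2, 0 °C; AcOH, 0 °C → rt; then THF, 2 M aq HCl, rt
Reagents that add atoms: 9-bromo-9-borabicyclo[3.3.1]nonane, BrB1C2CCCC1CCC2
Why: Bromoboration and protodeboronation as in step 3 give the 2-bromo-1-alkene, and because aqueous acid removes the silyl ether in the same flask, any earlier loss of it to the Lewis-acidic borane does no harm.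

Step 10
Reactants: 21 (S)-7-bromo-3-methyloct-7-en-1-ol; 6 dienoate boronate
Product: 22 methyl (2E,4E,10S)-12-hydroxy-2,10-dimethyl-6-methylidenedodeca-2,4-dienoate
Conditions: Pd(dppf)Cl2 (5 mol %), K3PO4 (2 M aq), THF, 45 °C, degassed
Reagents that add atoms: none
Why: Suzuki–Miyaura sp2–sp2 coupling proceeds with retention at both partners and tolerates the free hydroxyl and the ester, and since 21 carries no boron it cannot couple with itself.

Step 11
Reactants: 22 hydroxy trienoate
Product: 23 methyl (2E,4E,10S)-2,10-dimethyl-6-methylidene-12-oxododeca-2,4-dienoate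
Conditions: Dess–Martin periodinane, CH2Cl2, 0 °C → rt
Reagents that add atoms: none
Why: Dess–Martin oxidation stops at the aldehyde under near-neutral conditions that leave the trienoate and the β-stereocentre alone.

Step 12
Reactants: 23 aldehyde; 24 2-(dichloromethyl)-4,4,5,5-tetramethyl-1,3,2-dioxaborolane
Product: 25 methyl (2E,4E,10S,12E)-2,10-dimethyl-6-methylidene-13-(4,4,5,5-tetramethyl-1,3,2-dioxaborolan-2-yl)trideca-2,4,12-trienoate
Conditions: 24 (2 equiv), CrCl2 (8 equiv), LiI (4 equiv), THF, rt, dark
Reagents that add atoms: none
Why: Takai–Utimoto olefination with the geminal dichromium reagent formed from 24 should give the E-alkenylboronate by elimination from the less crowded adduct, and it is run only after the bromoalkene has been used up, so that no molecule ever holds both coupling handles.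

Step 13
Reactants: 25 alkenylboronate; 11 7-bromo-3-methylideneocta-1,7-diene
Product: 26 methyl (2E,4E,10S,12E)-2,10-dimethyl-6,14,18-trimethylideneicosa-2,4,12,19-tetraenoate (the heptaene ester)
Conditions: Pd(dppf)Cl2 (5 mol %), K3PO4 (2 M aq), THF, 40 °C, BHT (trace), degassed, dark
Reagents that add atoms: none
Why: Suzuki–Miyaura coupling with retention of the E-geometry completes the carbon chain and creates the ring B diene, under mild degassed conditions with a radical inhibitor to keep the heptaene from polymerising.

Step 14
Reactants: 26 heptaene ester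
Product: 30 methyl (E)-3-{4-[(4S)-5-{4-[3-(furan-3-yl)propyl]furan-2-yl}-4-methylpentyl]furan-2-yl}-2-methylprop-2-enoate, via tris-endoperoxide 27 (not isolated), via tris-hydroxycarbonyl compound 28 (not isolated), via tris-lactol 29 (not isolated)
Conditions: O2 (slow stream), tetraphenylporphyrin (1 mol %), CH2Cl2 (0.02 M), −20 °C, white LED; lamp off, Ar sparge, flask wrapped in foil; DABCO (0.3 equiv), 0 °C → rt; Amberlyst-15 (H+ form), 4 Å MS, 0 °C → rt
Reagents that add atoms: dioxygen, O=O
Why: Sensitised singlet oxygen adds in a concerted, suprafacial [4+2] fashion to the s-cis conformer of each 2-substituted 1,3-diene of 26, whose four carbons are C2–C5 of the later rings A, B and C, so that three six-membered 3,6-dihydro-1,2-dioxines (27) and all six C–O bonds arise before any furan exists. The sequence is the known dye-sensitised diene photooxygenation, Kornblum–DeLaMare rearrangement and cyclodehydration that turns 2-alkylbutadienes into 3-alkylfurans, used here at three sites of one chain. After the lamp is off and oxygen has been purged, DABCO abstracts a proton geminal to peroxide oxygen and breaks each O–O bond to give 28, a (Z)-γ-hydroxy enone at ring A (loss of the doubly allylic C2–H) and (Z)-γ-hydroxy enals at rings B and C; in each of the three rings the hydroxyl then closes 5-exo-trig onto the carbonyl carbon (29), and the sulfonic acid resin, which also binds the amine, removes water to aromatise. No stereocentre is set: the peroxide-bearing sp3 carbons of rings A and B form without control and end as sp2 atoms, and the methyl-bearing centre of the tether lies outside every reacting array. Two selectivities are required, cycloaddition over the ene reaction and, within the trienoate, attack at the outer diene, and both are built into 26, whose only trisubstituted C=C bond is the electron-poor enoate (the other alkenes are slow ene partners) and whose ester-bearing diene would have to turn its C2 methyl group inward to become s-cis. Over-oxidation of the products is excluded by timing, and DABCO in addition quenches any stray singlet oxygen physically.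

Step 15
Reactants: 30 methyl ester
Product: 32 (E)-3-{4-[(4S)-5-{4-[3-(furan-3-yl)propyl]furan-2-yl}-4-methylpentyl]furan-2-yl}-2-methylprop-2-enoic acid (target), via lithium carboxylate 31 (not isolated)
Conditions: LiOH·H2O (5 equiv), THF–MeOH–H2O, rt, Ar, dark; 1 M HCl to about pH 4, 0 °C
Reagents that add atoms: lithium hydroxide, [Li+].[OH-]
Why: Saponification (BAc2) of the unhindered methyl ester uses conditions to which furans are inert, and cold, brief acidification under argon in the dark spares the acid- and oxygen-sensitive trisfuran.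

**Compound list**

1 | 3,3-diethoxyprop-1-yne | C#CC(OCC)OCC | starting material
2 | pinacolborane | B1OC(C)(C)C(C)(C)O1 | starting material
3 | (E)-2-(3,3-diethoxyprop-1-en-1-yl)-4,4,5,5-tetramethyl-1,3,2-dioxaborolane | CCOC(OCC)/C=C/B1OC(C)(C)C(C)(C)O1 | intermediate
4 | (E)-3-(4,4,5,5-tetramethyl-1,3,2-dioxaborolan-2-yl)prop-2-enal | O=C/C=C/B1OC(C)(C)C(C)(C)O1 | intermediate
5 | methyl 2-(triphenylphosphoranylidene)propanoate | COC(=O)C(C)=P(c1ccccc1)(c1ccccc1)c1ccccc1 | starting material
6 | methyl (2E,4E)-2-methyl-5-(pinacolboryl)penta-2,4-dienoate | COC(=O)/C(C)=C/C=C/B1OC(C)(C)C(C)(C)O1 | intermediate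
7 | hepta-1,6-diyne | C#CCCCC#C | starting material
8 | (1Z,6Z)-2,6-dibromo-1,7-bis(9-borabicyclo[3.3.1]nonan-9-yl)hepta-1,6-diene | Br/C(CCC/C(Br)=C/B1C2CCCC1CCC2)=C\B1C2CCCC1CCC2 | intermediate
9 | 2,6-dibromohepta-1,6-diene | C=C(Br)CCCC(Br)=C | intermediate
10 | vinylboronic acid pinacol ester | C=CB1OC(C)(C)C(C)(C)O1 | starting material
11 | 7-bromo-3-methylideneocta-1,7-diene | C=CC(=C)CCCC(Br)=C | intermediate
12 | (S)-citronellol, (3S)-3,7-dimethyloct-6-en-1-ol | CC(C)=CCC[C@H](C)CCO | starting material
13 | (S)-tert-butyl[(3,7-dimethyloct-6-en-1-yl)oxy]dimethylsilane | CC(C)=CCC[C@H](C)CCO[Si](C)(C)C(C)(C)C | intermediate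
14 | (S)-6-[(tert-butyldimethylsilyl)oxy]-4-methylhexanal | O=CCC[C@H](C)CCO[Si](C)(C)C(C)(C)C | intermediate
15 | (S)-6-[(tert-butyldimethylsilyl)oxy]-4-methylhexan-1-ol | OCCC[C@H](C)CCO[Si](C)(C)C(C)(C)C | intermediate
16 | (S)-tert-butyl[(6-iodo-3-methylhexyl)oxy]dimethylsilane | ICCC[C@H](C)CCO[Si](C)(C)C(C)(C)C | intermediate
17 | lithium acetylide–ethylenediamine complex | [Li+].[C-]#C.NCCN | starting material
18 | (S)-tert-butyldimethyl[(3-methyloct-7-yn-1-yl)oxy]silane | C#CCCC[C@H](C)CCO[Si](C)(C)C(C)(C)C | intermediate
19 | (S,Z)-[7-bromo-8-(9-borabicyclo[3.3.1]nonan-9-yl)-3-methyloct-7-en-1-yl] TBS ether | Br/C(CCC[C@H](C)CCO[Si](C)(C)C(C)(C)C)=C\B1C2CCCC1CCC2 | intermediate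
20 | (S)-[(7-bromo-3-methyloct-7-en-1-yl)oxy](tert-butyl)dimethylsilane | C=C(Br)CCC[C@H](C)CCO[Si](C)(C)C(C)(C)C | intermediate
21 | (S)-7-bromo-3-methyloct-7-en-1-ol | C=C(Br)CCC[C@H](C)CCO | intermediate
22 | methyl (2E,4E,10S)-12-hydroxy-2,10-dimethyl-6-methylidenedodeca-2,4-dienoate | C=C(CCC[C@H](C)CCO)/C=C/C=C(\C)C(=O)OC | intermediate
23 | methyl (2E,4E,10S)-2,10-dimethyl-6-methylidene-12-oxododeca-2,4-dienoate | C=C(CCC[C@H](C)CC=O)/C=C/C=C(\C)C(=O)OC | intermediate
24 | 2-(dichloromethyl)-4,4,5,5-tetramethyl-1,3,2-dioxaborolane | ClC(Cl)B1OC(C)(C)C(C)(C)O1 | starting material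
25 | methyl (2E,4E,10S,12E)-2,10-dimethyl-6-methylidene-13-(pinacolboryl)trideca-2,4,12-trienoate | C=C(CCC[C@H](C)C/C=C/B1OC(C)(C)C(C)(C)O1)/C=C/C=C(\C)C(=O)OC | intermediate
26 | methyl (2E,4E,10S,12E)-2,10-dimethyl-6,14,18-trimethylideneicosa-2,4,12,19-tetraenoate | C=C(CCC[C@H](C)C/C=C/C(=C)CCCC(=C)C=C)/C=C/C=C(\C)C(=O)OC | intermediate
27 | tris(3,6-dihydro-1,2-dioxine), (S) at the methyl-bearing carbon, mixed at the two peroxide CH carbons | COC(=O)/C(C)=C/C1OOCC(CCC[C@H](C)CC2OOCC(CCCC3=CCOOC3)=C2)=C1 | intermediate
28 | tris[(Z)-γ-hydroxy enone/enal], representative regioisomer, carbinol carbon mixed | COC(=O)/C(C)=C/C(=O)/C=C(\CO)CCC[C@H](C)CC(O)/C=C(\C=O)CCC/C(C=O)=C/CO | intermediate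
29 | tris(2-hydroxy-2,5-dihydrofuran), representative regioisomer, ring stereocentres mixed | COC(=O)/C(C)=C/C1(O)C=C(CCC[C@H](C)CC2C=C(CCCC3=CCOC3O)C(O)O2)CO1 | intermediate
30 | methyl (E)-3-{4-[(4S)-5-{4-[3-(furan-3-yl)propyl]furan-2-yl}-4-methylpentyl]furan-2-yl}-2-methylprop-2-enoate | C/C(=C\c1cc(CCC[C@H](C)Cc2cc(CCCc3ccoc3)co2)co1)C(=O)OC | intermediate
31 | lithium salt of the target acid | C/C(=C\c1cc(CCC[C@H](C)Cc2cc(CCCc3ccoc3)co2)co1)C(=O)[O-].[Li+] | intermediate
32 | (E)-3-{4-[(4S)-5-{4-[3-(furan-3-yl)propyl]furan-2-yl}-4-methylpentyl]furan-2-yl}-2-methylprop-2-enoic acid | C/C(=C\c1cc(CCC[C@H](C)Cc2cc(CCCc3ccoc3)co2)co1)C(=O)O | target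

Total step count: 15. Longest linear sequence: 11 (steps 5–15).

**Steps most likely to fail**

1. **Step 14.** The three dienes may take up oxygen at unequal rates. Long irradiation then lets ene-type hydroperoxidation, dye bleaching and radical decay of the peroxides formed first creep in. After the lamp is off, base-induced fragmentation may compete with clean rearrangement, and acid may resinify the nascent furans.
   - Fallback: it sets out from tris-endoperoxide 27, which is worked up cold and in the dark instead of being treated with base.
   - Thiourea in MeOH at rt reduces the three O–O bonds to the hexaol tris[(Z)-2-ene-1,4-diol] F1, which is stable enough to be purified.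
   - Oxidation with pyridinium chlorochromate, [C5H5NH][CrO3Cl], in CH2Cl2 raises one allylic hydroxyl of each unit to the carbonyl level.
   - The material then passes through 28 and 29, and the mildly acidic medium removes water. The route is rejoined at 30.
   - A reduction–oxidation pair with an isolable intermediate thus replaces the redox-neutral base isomerisation.

2. **Step 4.** Double vinylation may compete, and three volatile, non-polar components of similar polarity may prove hard to separate.
   - Fallback: it sets out from 9 and 25 and moves the desymmetrisation onto the polar partner.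
   - Boronate 25 is coupled with a four- to fivefold excess of 9 (Pd(dppf)Cl2, K3PO4 aq, THF, 40 °C) to give the bromopentaene ester methyl (2E,4E,10S,12E)-18-bromo-2,10-dimethyl-6,14-dimethylidenenonadeca-2,4,12,18-tetraenoate F2.
   - The ester group of F2 makes removal of surplus 9 on silica trivial.
   - A second Suzuki coupling with 10 returns to the route at 26. Compound 11 and steps 4 and 13 are then not needed.

3. **Step 12.** Olefination may be incomplete, the large excess of divalent chromium may reduce or pinacol-couple the aldehyde, and the E-selectivity may erode.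
   - Fallback: it sets out from 23.
   - Ohira–Bestmann homologation (dimethyl (1-diazo-2-oxopropyl)phosphonate, K2CO3, MeOH, 0 °C → rt, where the methyl ester can only exchange with itself) gives the terminal alkyne methyl (2E,4E,10S)-2,10-dimethyl-6-methylidenetrideca-2,4-dien-12-ynoate F3.
   - Cp2ZrHCl-catalysed syn hydroboration with 2, as in step 1, is selective for the terminal alkyne over the conjugated triene and returns to the route at 25.

**Further compounds**

F1 | step 14 | tris[(Z)-2-ene-1,4-diol] hexaol, (S) at the methyl-bearing carbon, carbinol CH carbons mixed | COC(=O)/C(C)=C/C(O)/C=C(\CO)CCC[C@H](C)CC(O)/C=C(\CO)CCC/C(CO)=C/CO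
F2 | step 4 | methyl (2E,4E,10S,12E)-18-bromo-2,10-dimethyl-6,14-dimethylidenenonadeca-2,4,12,18-tetraenoate | C=C(CCC[C@H](C)C/C=C/C(=C)CCCC(Br)=C)/C=C/C=C(\C)C(=O)OC
F3 | step 12 | methyl (2E,4E,10S)-2,10-dimethyl-6-methylidenetrideca-2,4-dien-12-ynoate | C=C(CCC[C@H](C)CC#C)/C=C/C=C(\C)C(=O)OC
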